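## Structural features

The target is a 15-membered benzoate macrolide. A 4-hydroxybenzoate esterifies the C13 carbinol, and the ring carbon ortho to the phenol (Ar5) carries a benzylic CH2 (C15) bonded to C14 of a cyclohexene (ring A), so the arene is bridged meta (Ar1 carboxyl, Ar4 OH, Ar5–C15). Numbering used throughout: ring A is C2(Me)=C3–C4–C5(Br)–C6(Me)–C14; the chain is C7–C8–C9(Br)–C10(Me)(OH)–C11–C12–C13(O)–CMe2Br. Ring A holds three contiguous stereocentres, C5 (S, secondary bromide), C6 (S, quaternary) and C14 (R), with Br, the C6 methyl and the C15 arm on one face and C7 on the other. The chain carries an anti bromohydrin (C9 R, C10 S) and, three carbons further, C13 (S) next to a tertiary bromide. Fragile groups are the tertiary bromide β to the ester oxygen (ionisation, elimination), the bromohydrin (epoxide closure whenever O10 is a free alkoxide under base), the homoallylic C5 bromide (expected equatorial in the half-chair, so without an antiperiplanar hydrogen) and the phenol. The real difficulty is not ring A but the acyclic centres C9, C10 and C13, which lie too far from ring A for substrate control, and closure of the macrocycle in the presence of three C–Br bonds. The key step uses the C10–C11–C12–C13 spacing: with C13 as a carboxylic acid and C9=C10 as an E alkene, one anti addition places Br on C9 and delivers the C10 oxygen from the acid, closing a γ-lactone.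

## Logic of the disconnections

**33 ⇒ 32.** The two O–Si bonds are cut last. A free phenol would quench the radical chemistry of the preceding step, and a free C10 hydroxyl next to the C9 bromide closes to an epoxide under base, so both stay masked to the end. The demand is a fluoride source that is neither basic nor strongly acidic, because of the tertiary bromide.

**32 ⇒ 31.** The tertiary C–Br bond (and one C–H) is cut, giving the isopropenyl group. The most fragile bond is thereby formed last, and 31 contains only robust functionality. The forward step must add Markovnikov to the 1,1-disubstituted alkene without touching C2=C3 and without ionic conditions.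

**31 ⇒ 30.** Both bonds to the ester carbonyl carbon (Ar1–C and C–O13) are cut. The macrocycle opens to an aryl bromide and a secondary alcohol, and the carbonyl carbon is inserted at ring closure, so no carboxyl group has to be carried. Zerovalent palladium must select the aryl bromide over two secondary alkyl bromides, and O10 must be protected against the base.

**30 ⇒ 29 ⇒ 27 + 28.** The C13–H bond is cut first, then the C13–isopropenyl bond. No neighbouring centre can direct C13, so it comes from reagent-controlled reduction of ketone 29. Ketone 29 comes from single addition of the three-carbon nucleophile 28 to the acyl donor 27.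

**27 ⇒ 25 ⇒ 24.** The O–Si bonds and the amide C–N bond are cut, reconnecting C13 to O10 as lactone 24. The lactone is the protected form of both the tertiary alcohol and the C13 acyl group. The aryl ester of 24 is exchanged for a silyl ether in the same two operations. Ring opening must not let the C10 alkoxide displace the C9 bromide.

**24 ⇒ 23 (key).** C9–Br and C10–O are cut, giving the E-alkenoic acid 23. Two stereocentres and one ring are removed in one step with fixed regiochemistry. The forward step needs catalyst face control and site selectivity over C2=C3. Two changes to the precursor serve this: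
- The phenol of 23 is an aryl ester, not a silyl ether. It survives the fluoride and base used earlier, it makes the arene and its oxygen non-nucleophilic toward the bromonium source, and it is removed without an extra step.
- The acid is brought in free, so no saponification is run on a molecule with base-labile groups.

**23 ⇒ 17 + 21.** The C8–C9 sp3–sp2 bond is cut. The geometry of the trisubstituted alkene is fixed in a small fragment (21), and the route becomes convergent. The forward step needs hydroboration of the vinyl group only and coupling at C–I, not at aryl C–Br.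

**21 ⇒ 20 ⇒ 18.** The oxidation level at C13 is adjusted, then C10–CH3 and C9–I are traced to syn carbometallation of a terminal alkyne, which fixes E geometry.

**17 ⇒ 16 ⇒ 15 ⇒ 14.** C7=C8 is cut (one-carbon olefination), then C3–H is returned to C3–O (enol triflate, then enol silyl ether). The C3 oxygen is what controls regiochemistry in ring formation and is removed afterwards. The demands are regiospecific trapping of the enolate (the C5 bromide is β to C3) and reduction of a vinyl triflate beside an aryl bromide.

**14 ⇒ 10 + 13.** C6–C14 and C4–C5 are cut ([4+2]). All three ring A stereocentres, including the quaternary carbon and the C–Br centre, come from two achiral components. The forward step needs the formyl-exo mode, face selectivity and "ortho/para" regiochemistry.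

**13 ⇒ 11; 10 ⇒ 9 ⇒ 7 + 8; 7 ⇒ 5 ⇒ 4 ⇒ 3 ⇒ 1 + 2.** These are bromination–dehydrobromination of an enal, enol silylation, olefination at C14=C2, oxidative cleavage of an allyl group, O-acylation, [3,3] shift of an aryl allyl ether, and O-allylation. Each is a standard operation on simple material.

## Other disconnections considered

**Alternative 1:** The cut is C6–C14 together with C5–Br, made across the finished macrocycle. A2 (the target as phenol acetate and C10 triethylsilyl ether) is opened to the 19-membered (E,E)-dienyl lactone A1. In the forward step Et2SBr·SbCl5Br would place bromonium on C5=C6 of A1, C14 of the C14=C2 alkene would attack C6 through a chair-like array, and loss of a proton from C3 would leave C2=C3. Ring A, the C5 bromide and three stereocentres would form while the ring contracts from 19 to 15 members.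
- In its favour: one step forms what steps 6–11 of the chosen plan form, and a 19-membered seco acid should close more readily than the 15-membered ring. On step economy and on ease of macrocyclisation this alternative is the better one. The E,E geometry translates into the correct relative configuration of C5, C6 and C14 through a chair.
- Against it here: A1 has two trisubstituted alkenes of similar nucleophilicity. The face of C5=C6 attacked relative to C9, C10 and C13 would depend only on the conformation of a flexible 19-membered ring, with no reagent control. The C2 cation can lose a proton in more than one direction or be trapped by the nearby arene. The tertiary bromide and the silyl ether must survive a strong halophilic Lewis acid.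
- Comparison: on structure, the chosen plan assigns a named control element to every stereocentre and is the more predictable. On mechanism, a cationic cascade is set against a pericyclic step plus a catalyst-controlled halocyclisation. A1 would still need the C9/C10 bromohydrin, for which it could use the same bromolactonisation, so the two are equal on that point.

**Alternative 2:** The cut is the pair of bonds to the ester carbonyl carbon. A4 (the macrolide with a 9,10-epoxide, an isopropenyl group and a phenol silyl ether) is opened to the aryl bromide alcohol A3 plus carbon monoxide. In the forward step Pd(OAc)2/Xantphos under CO would turn Ar1–Br into an aroylpalladium that the C13 hydroxyl captures.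
- In its favour: the carboxyl carbon is added only at ring closure, so no acid or ester is carried. The 9,10-epoxide is a base-stable mask of the bromohydrin, with no C9 bromide to eliminate and no alkoxide to close during the hot, basic carbonylation. On this point the alternative is better than the chosen plan, which takes C9–Br and a C10 silyl ether through step 20.
- Against it here: the epoxide must be made with reagent control beside C2=C3. It must then be opened late by bromide at secondary C9 with inversion, in competition with opening at tertiary C10, on a molecule that must also be hydrobrominated at the isopropenyl group.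
- Comparison: the ring-closing event is the same as step 20 of the chosen plan, so on macrocyclisation (structure, mechanism, risk from the C5 bromide) the two are equal. The difference is at C9/C10. The chosen plan sets Br and O in one anti addition of fixed regiochemistry, whereas this alternative needs an epoxidation and an opening of uncertain regiochemistry. Step counts are about equal.

**Alternative 3:** The cut is C6–C14 and C4–C5 of ring A. A6 (ring A aldehyde with a C3 silyl enol ether and a phenol silyl ether) goes back to the bis-silyl diene A5 and the bromo-enal 13. In the forward step a chiral oxazaborolidinium Lewis acid promotes the [4+2] addition.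
- In its favour: three contiguous stereocentres, including the quaternary carbon and the C–Br centre, come from two cheap achiral components, early, where optimisation is inexpensive.
- Against it here: the formyl-exo mode is required, and the C3 oxygen costs two later steps. In A5 and A6 both the enol and the phenol are silyl ethers, so fluoride-mediated conversion of the enol ether into a triflate would also strip the phenol. As the strategic step it leaves C9, C10, C13 and the macrocycle unaddressed.
- Comparison: this is not a rival. The chosen plan contains the same cycloaddition as step 8, with a pivalate in place of the phenol silyl ether, so the two are equal on ring A structure and step economy. As the step carrying the strategy it comes too early, because the difficult remote centres are handled by the halocyclisation.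

Key step: step 15

Assumption (chemistry): ylide 8 and Grignard reagent 28 are bought as such; the sense of induction in steps 8 and 15 is taken from the accepted binding models of the two catalyst families, and the other hand (antipode or pseudoenantiomer) is available in both cases.

## Steps

Step 1
Reactants: 1 4-bromophenol; 2 allyl bromide
Product: 3 1-(allyloxy)-4-bromobenzene
Conditions: K2CO3, acetone, reflux
Reagents that add atoms: none
Why: Williamson O-alkylation of the phenoxide; carbonate in acetone favours O- over C-alkylation.

Step 2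
Reactants: 3 1-(allyloxy)-4-bromobenzene
Product: 4 2-allyl-4-bromophenol
Conditions: N,N-diethylaniline, 195 °C
Reagents that add atoms: none
Why: Aromatic Claisen rearrangement ([3,3]) then tautomerisation; the para position is blocked by bromine, so only the ortho-allyl phenol can form.

Step 3
Reactants: 4 2-allyl-4-bromophenol
Product: 5 2-allyl-4-bromophenyl pivalate
Conditions: PivCl, Et3N, DMAP (cat.), CH2Cl2, 0 °C → rt
Reagents that add atoms: pivaloyl chloride (CC(C)(C)C(=O)Cl)
Why: Acylation of the phenol; the hindered aryl ester tolerates fluoride, ylides and mild aqueous base and makes the arene and its oxygen non-nucleophilic for the later NBS step.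

Step 4
Reactants: 5 2-allyl-4-bromophenyl pivalate
Product: 7 4-bromo-2-(2-oxoethyl)phenyl pivalate, via ozonide 6 (not isolated)
Conditions: O3, CH2Cl2, −78 °C; then PPh3, −78 °C → rt
Reagents that add atoms: ozone ([O-][O+]=O)
Why: Ozonolysis of the terminal alkene with reductive work-up; the acylated ring is too electron-poor to compete, and the enolisable arylacetaldehyde is used crude.

Step 5
Reactants: 7 4-bromo-2-(2-oxoethyl)phenyl pivalate; 8 3-(triphenylphosphoranylidene)butan-2-one
Product: 9 4-bromo-2-[(2E)-3-methyl-4-oxopent-2-en-1-yl]phenyl pivalate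
Conditions: toluene, 50 °C
Reagents that add atoms: none
Why: Wittig olefination with a stabilised α-methyl acyl ylide should give the E trisubstituted enone (acyl trans to the CH2Ar group) under neutral conditions that do not move the double bond toward the arene.

Step 6
Reactants: 9 4-bromo-2-[(2E)-3-methyl-4-oxopent-2-en-1-yl]phenyl pivalate
Product: 10 4-bromo-2-[(2E)-3-methyl-4-(triisopropylsilyloxy)penta-2,4-dien-1-yl]phenyl pivalate
Conditions: TIPSOTf, Et3N, CH2Cl2, −78 → 0 °C
Reagents that add atoms: triisopropylsilyl triflate (CC(C)[Si](C(C)C)(C(C)C)OS(=O)(=O)C(F)(F)F)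
Why: Soft enolisation: O-silylation of the ketone and loss of an α′ methyl proton give the cross-conjugated 2-silyloxy diene kinetically, leaving the E geometry of C2=C14 untouched.

Step 7
Reactants: 11 methacrolein
Product: 13 (E)-3-bromo-2-methylprop-2-enal, via 2,3-dibromo-2-methylpropanal 12 (not isolated)
Conditions: Br2, CH2Cl2, 0 °C; then Et3N, 0 °C → rt
Reagents that add atoms: bromine (BrBr)
Why: Bromine addition, then amine-induced E2 loss of HBr (tertiary α-bromide, hydrogen from the CH2Br carbon) gives the conjugated β-bromo enal; the E isomer (Br trans to CHO) is the stable one.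

Step 8
Reactants: 10 4-bromo-2-[(2E)-3-methyl-4-(triisopropylsilyloxy)penta-2,4-dien-1-yl]phenyl pivalate; 13 (E)-3-bromo-2-methylprop-2-enal
Product: 14 (1R,2R,6S)-6-bromo-2-(5-bromo-2-pivaloyloxybenzyl)-1,3-dimethyl-4-(triisopropylsilyloxy)cyclohex-3-ene-1-carbaldehyde
Conditions: oxazaborolidinium triflimide from (R)-α,α-diphenylprolinol, o-tolylboronic acid and HNTf2 (20 mol%), CH2Cl2, −78 → −40 °C
Reagents that add atoms: none
Why: Lewis acid-catalysed Diels–Alder reaction of an α-branched enal; the silyloxy group makes C4 the nucleophilic terminus, so C4 bonds to the β-carbon C5 and C14 to C6, and the E dienophile keeps Br and the C6 methyl cis. The formyl-exo transition state expected for α-substituted enals with this catalyst class and (E)-1-substituted 3-silyloxy dienes places C15 cis to the methyl and trans to the formyl group, and the catalyst's face selection sets the absolute configuration.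

Step 9
Reactants: 14 (1R,2R,6S)-6-bromo-2-(5-bromo-2-pivaloyloxybenzyl)-1,3-dimethyl-4-(triisopropylsilyloxy)cyclohex-3-ene-1-carbaldehyde
Product: 15 (1R,2R,6S)-6-bromo-2-(5-bromo-2-pivaloyloxybenzyl)-1,3-dimethyl-4-(trifluoromethylsulfonyloxy)cyclohex-3-ene-1-carbaldehyde
Conditions: CsF, PhNTf2, DME, 23 °C
Reagents that add atoms: N-phenylbis(trifluoromethanesulfonimide) (FC(F)(F)S(=O)(=O)N(c1ccccc1)S(=O)(=O)C(F)(F)F)
Why: Fluoride cleaves the enol silyl ether, and the enolate is O-triflated by the PhNTf2 already present before it can equilibrate toward C4, which would expel the C5 bromide. The aryl pivalate is inert to CsF, where a phenol silyl ether would be lost.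

Step 10
Reactants: 15 (1R,2R,6S)-6-bromo-2-(5-bromo-2-pivaloyloxybenzyl)-1,3-dimethyl-4-(trifluoromethylsulfonyloxy)cyclohex-3-ene-1-carbaldehyde
Product: 16 (1R,2R,6S)-6-bromo-2-(5-bromo-2-pivaloyloxybenzyl)-1,3-dimethylcyclohex-3-ene-1-carbaldehyde
Conditions: Pd(OAc)2 (5 mol%), PPh3, HCO2H, n-Bu3N, DMF, 40 °C
Reagents that add atoms: none
Why: Palladium-catalysed formate reduction of an enol triflate; with PPh3 at 40 °C zerovalent palladium should insert into the vinyl C–OTf bond much faster than into the aryl C–Br bond, and unactivated secondary alkyl bromides do not add under these conditions.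

Step 11
Reactants: 16 (1R,2R,6S)-6-bromo-2-(5-bromo-2-pivaloyloxybenzyl)-1,3-dimethylcyclohex-3-ene-1-carbaldehyde
Product: 17 4-bromo-2-{[(1R,5S,6S)-5-bromo-6-ethenyl-2,6-dimethylcyclohex-2-en-1-yl]methyl}phenyl pivalate
Conditions: Ph3PCH3Br, KN(SiMe3)2, THF, 0 °C; then 16, −78 → 0 °C
Reagents that add atoms: methyltriphenylphosphonium bromide (C[P+](c1ccccc1)(c1ccccc1)c1ccccc1.[Br-])
Why: Wittig methylenation of a non-enolisable hindered aldehyde; the aldehyde is far more electrophilic than the pivalate, and the equatorial C5 bromide has no antiperiplanar hydrogen for the ylide to remove.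

Step 12
Reactants: 18 pent-4-yn-1-ol
Product: 20 (E)-5-iodo-4-methylpent-4-en-1-ol, via alkenylalane 19 (not isolated)
Conditions: AlMe3 (3 equiv), Cp2ZrCl2 (25 mol%), CH2Cl2, 0 °C → rt; then I2, THF, −30 °C
Reagents that add atoms: trimethylaluminium (C[Al](C)C); iodine (II)
Why: Zirconium-catalysed carboalumination (Negishi) adds Me and Al syn across the alkyne with Al on the terminal carbon; iodinolysis with retention gives the E vinyl iodide, which fixes the geometry of the future C9=C10.

Step 13
Reactants: 20 (E)-5-iodo-4-methylpent-4-en-1-ol
Product: 21 (E)-5-iodo-4-methylpent-4-enoic acid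
Conditions: TEMPO (cat.), PhI(OAc)2, MeCN/H2O, rt
Reagents that add atoms: water (O)
Why: Oxoammonium-mediated oxidation takes the primary alcohol through the aldehyde hydrate to the acid; the vinyl iodide is inert.

Step 14
Reactants: 17 4-bromo-2-{[(1R,5S,6S)-5-bromo-6-ethenyl-2,6-dimethylcyclohex-2-en-1-yl]methyl}phenyl pivalate; 21 (E)-5-iodo-4-methylpent-4-enoic acid
Product: 23 (4E)-7-[(1S,2R,6S)-6-bromo-2-(5-bromo-2-pivaloyloxybenzyl)-1,3-dimethylcyclohex-3-en-1-yl]-4-methylhept-4-enoic acid, via B-alkyl-9-BBN borane 22 (not isolated)
Conditions: 9-BBN-H, THF, 0 °C → rt; then 21, Pd(dppf)Cl2 (5 mol%), AsPh3, aq. K3PO4, DMF, rt; work-up at pH 4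
Reagents that add atoms: none
Why: B-alkyl Suzuki–Miyaura coupling: 9-BBN hydroborates the monosubstituted vinyl group and not the hindered ring alkene, and the alkylborane couples with the vinyl iodide at rt with retention of E geometry while aryl and alkyl bromides stay intact. The acid enters as its carboxylate, so no ester hydrolysis is needed.

Step 15
Reactants: 23 (4E)-7-[(1S,2R,6S)-6-bromo-2-(5-bromo-2-pivaloyloxybenzyl)-1,3-dimethylcyclohex-3-en-1-yl]-4-methylhept-4-enoic acid
Product: 24 (5S)-5-{(1R)-1-bromo-3-[(1S,2R,6S)-6-bromo-2-(5-bromo-2-pivaloyloxybenzyl)-1,3-dimethylcyclohex-3-en-1-yl]propyl}-5-methyloxolan-2-one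
Conditions: NBS (1.2 equiv), quinidine-derived amino-thiocarbamate catalyst (9-O-(N-arylthiocarbamoyl)quinidine, 10 mol%), 4-nitrobenzenesulfonamide (additive), CHCl3/toluene, −60 °C, dark
Reagents that add atoms: N-bromosuccinimide (O=C1CCC(=O)N1Br)
Why: The thiocarbamate sulfur takes up Br+ from NBS while the quinuclidine nitrogen holds the carboxylic acid as an ion pair, so bromine is passed to one face of the E alkene C9=C10 and the carboxylate opens the bromonium ion at tertiary C10 from the opposite face. The closest known reaction type is the amino-thiocarbamate-catalysed enantioselective 5-exo bromolactonisation of 4-substituted alk-4-enoic acids, a trialkyl E alkene lying at the edge of that scope. The γ-lactone closes by 5-exo-tet attack of the carboxylate oxygen on C10 (Markovnikov opening of the bromonium ion). C9 (R) is set by the catalyst's choice of alkene face, ring A being too remote to bias it; C10 (S) follows stereospecifically from anti addition to the E alkene fixed in step 12. The step needs face selectivity (the quinine-derived pseudoenantiomer is used if the first catalyst delivers the other face), Markovnikov regiochemistry (tertiary C10 carries the charge, 6-endo attack at C9 is disfavoured) and site selectivity over C2=C3. Site selectivity comes from the acid tether, which holds the catalyst next to C9=C10 and makes bromination there irreversible, whereas C2=C3 is hindered and has no internal nucleophile because the aryl oxygen is an ester. The electron-poor aryl pivalate also keeps NBS off the arene.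

Step 16
Reactants: 24 (5S)-5-{(1R)-1-bromo-3-[(1S,2R,6S)-6-bromo-2-(5-bromo-2-pivaloyloxybenzyl)-1,3-dimethylcyclohex-3-en-1-yl]propyl}-5-methyloxolan-2-one
Product: 25 (4S,5R)-5-bromo-7-[(1S,2R,6S)-6-bromo-2-(5-bromo-2-hydroxybenzyl)-1,3-dimethylcyclohex-3-en-1-yl]-4-hydroxy-N-methoxy-N,4-dimethylheptanamide
Conditions: MeNH(OMe)·HCl (6 equiv), AlMe3 (6 equiv), CH2Cl2, 0 → 35 °C; cold aq. potassium sodium tartrate work-up; used at once
Reagents that add atoms: N,O-dimethylhydroxylamine hydrochloride (CNOC.Cl)
Why: Weinreb aminolysis: the aluminium amide opens the lactone to the N-methoxy-N-methylamide and also cleaves the activated aryl pivalate, so the phenol is freed without a separate step. The C10 oxygen is held as a weakly nucleophilic aluminium alkoxide, which should not displace the C9 bromide; the crude product is silylated immediately to prevent relactonisation.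

Step 17
Reactants: 25 (4S,5R)-5-bromo-7-[(1S,2R,6S)-6-bromo-2-(5-bromo-2-hydroxybenzyl)-1,3-dimethylcyclohex-3-en-1-yl]-4-hydroxy-N-methoxy-N,4-dimethylheptanamide
Product: 27 (4S,5R)-5-bromo-7-[(1S,2R,6S)-6-bromo-2-(5-bromo-2-(tert-butyldimethylsilyloxy)benzyl)-1,3-dimethylcyclohex-3-en-1-yl]-N-methoxy-N,4-dimethyl-4-(triethylsilyloxy)heptanamide, via aryl TBS ether 26 (not isolated)
Conditions: TBSCl, imidazole, CH2Cl2, 0 °C; then 2,6-lutidine, TESOTf, −78 → 0 °C
Reagents that add atoms: tert-butyldimethylsilyl chloride (CC(C)(C)[Si](C)(C)Cl); triethylsilyl triflate (CC[Si](CC)(CC)OS(=O)(=O)C(F)(F)F)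
Why: The silyl chloride takes only the phenol, and the silyl triflate then silylates the hindered tertiary hydroxyl; this blocks relactonisation and any later base-induced epoxide closure.

Step 18
Reactants: 27 (4S,5R)-5-bromo-7-[(1S,2R,6S)-6-bromo-2-(5-bromo-2-(tert-butyldimethylsilyloxy)benzyl)-1,3-dimethylcyclohex-3-en-1-yl]-N-methoxy-N,4-dimethyl-4-(triethylsilyloxy)heptanamide; 28 isopropenylmagnesium bromide
Product: 29 (6S,7R)-7-bromo-9-[(1S,2R,6S)-6-bromo-2-(5-bromo-2-(tert-butyldimethylsilyloxy)benzyl)-1,3-dimethylcyclohex-3-en-1-yl]-2,6-dimethyl-6-(triethylsilyloxy)non-1-en-3-one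
Conditions: THF, −20 → 0 °C; inverse quench into cold aq. NH4Cl
Reagents that add atoms: none
Why: Weinreb ketone synthesis: the chelated tetrahedral intermediate prevents a second addition, and the inverse quench keeps the released amine from adding to the new enone. The neopentyl-type secondary bromides and the aryl bromide do not react with the Grignard reagent at this temperature.

Step 19
Reactants: 29 (6S,7R)-7-bromo-9-[(1S,2R,6S)-6-bromo-2-(5-bromo-2-(tert-butyldimethylsilyloxy)benzyl)-1,3-dimethylcyclohex-3-en-1-yl]-2,6-dimethyl-6-(triethylsilyloxy)non-1-en-3-one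
Product: 30 (3S,6S,7R)-7-bromo-9-[(1S,2R,6S)-6-bromo-2-(5-bromo-2-(tert-butyldimethylsilyloxy)benzyl)-1,3-dimethylcyclohex-3-en-1-yl]-2,6-dimethyl-6-(triethylsilyloxy)non-1-en-3-ol
Conditions: (R)-2-methyl-CBS-oxazaborolidine, catecholborane, toluene, −78 °C
Reagents that add atoms: none
Why: Corey–Bakshi–Shibata reduction: the isopropenyl group acts as the large substituent, so the R catalyst should deliver hydride to give the 13S allylic alcohol by reagent control. Catecholborane at −78 °C reduces 1,2 and does not hydroborate the alkenes.

Step 20
Reactants: 30 (3S,6S,7R)-7-bromo-9-[(1S,2R,6S)-6-bromo-2-(5-bromo-2-(tert-butyldimethylsilyloxy)benzyl)-1,3-dimethylcyclohex-3-en-1-yl]-2,6-dimethyl-6-(triethylsilyloxy)non-1-en-3-ol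
Product: 31 15-membered lactone (5S,6S,9R,10S,13S,14R) with isopropenyl on C13 and C10–OSiEt3 and Ar4–OSiMe2t-Bu
Conditions: Pd(OAc)2 (10 mol%), Xantphos, CO (1 atm), Et3N, toluene, 90 °C, slow addition (final 2 mM)
Reagents that add atoms: carbon monoxide ([C-]#[O+])
Why: Intramolecular palladium-catalysed alkoxycarbonylation (carbonylative macrolactonisation): oxidative addition at the aryl bromide, CO insertion and capture of the aroylpalladium by the C13 hydroxyl form Ar1–C(=O) and C(=O)–O13. The wide-bite-angle ligand allows 1 atm CO, high dilution favours the ring, and unactivated secondary alkyl bromides should not add to zerovalent palladium here; no stereocentre is touched.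

Step 21
Reactants: 31 15-membered lactone (5S,6S,9R,10S,13S,14R) with isopropenyl on C13 and C10–OSiEt3 and Ar4–OSiMe2t-Bu
Product: 32 bis-silyl ether of the target (C10–OSiEt3 and Ar4–OSiMe2t-Bu; CMe2Br on C13)
Conditions: Co(acac)2 (0.5 equiv), t-BuOOH (initiator), Et3SiH, TsBr, n-PrOH/CH2Cl2, 23 °C
Reagents that add atoms: p-toluenesulfonyl bromide (Cc1ccc(cc1)S(=O)(=O)Br)
Why: Mukaiyama-type hydrogen-atom-transfer hydrobromination: the cobalt hydride gives H to the CH2 terminus of the 1,1-disubstituted alkene, and the tertiary radical abstracts bromine from TsBr (Markovnikov). The hindered trisubstituted ring alkene should react more slowly, as in terpene dienes that carry both alkene types, and the phenol is kept silylated because a free phenol would quench the radical.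

Step 22
Reactants: 32 bis-silyl ether of the target (C10–OSiEt3 and Ar4–OSiMe2t-Bu; CMe2Br on C13)
Product: 33 CNP0215732.1 (5S,6S,9R,10S,13S,14R)
Conditions: HF·pyridine, pyridine/THF, 0 °C → rt
Reagents that add atoms: none
Why: Fluoride-mediated desilylation of the aryl and tertiary silyl ethers under buffered, non-basic conditions, so no alkoxide is formed that could close the bromohydrin to an epoxide or eliminate the tertiary bromide.

## Compound list

1 | 4-bromophenol | Oc1ccc(Br)cc1 | starting material
2 | allyl bromide | C=CCBr | starting material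
3 | 1-(allyloxy)-4-bromobenzene | C=CCOc1ccc(Br)cc1 | intermediate
4 | 2-allyl-4-bromophenol | C=CCc1cc(Br)ccc1O | intermediate
5 | 2-allyl-4-bromophenyl pivalate | C=CCc1cc(Br)ccc1OC(=O)C(C)(C)C | intermediate
6 | 3-(5-bromo-2-pivaloyloxybenzyl)-1,2,4-trioxolane (ozonide) | CC(C)(C)C(=O)Oc1ccc(Br)cc1CC1OCOO1 | intermediate
7 | 4-bromo-2-(2-oxoethyl)phenyl pivalate | O=CCc1cc(Br)ccc1OC(=O)C(C)(C)C | intermediate
8 | 3-(triphenylphosphoranylidene)butan-2-one | CC(=O)C(C)=P(c1ccccc1)(c1ccccc1)c1ccccc1 | starting material
9 | 4-bromo-2-[(2E)-3-methyl-4-oxopent-2-en-1-yl]phenyl pivalate | CC(=O)/C(C)=C/Cc1cc(Br)ccc1OC(=O)C(C)(C)C | intermediate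
10 | 4-bromo-2-[(2E)-3-methyl-4-(triisopropylsilyloxy)penta-2,4-dien-1-yl]phenyl pivalate | C=C(O[Si](C(C)C)(C(C)C)C(C)C)/C(C)=C/Cc1cc(Br)ccc1OC(=O)C(C)(C)C | intermediate
11 | methacrolein | CC(=C)C=O | starting material
12 | 2,3-dibromo-2-methylpropanal | O=CC(C)(Br)CBr | intermediate
13 | (E)-3-bromo-2-methylprop-2-enal | O=C/C(C)=C/Br | intermediate
14 | (1R,2R,6S)-6-bromo-2-(5-bromo-2-pivaloyloxybenzyl)-1,3-dimethyl-4-(triisopropylsilyloxy)cyclohex-3-ene-1-carbaldehyde | CC1=C(O[Si](C(C)C)(C(C)C)C(C)C)C[C@H](Br)[C@@](C)(C=O)[C@@H]1Cc1cc(Br)ccc1OC(=O)C(C)(C)C | intermediate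
15 | (1R,2R,6S)-6-bromo-2-(5-bromo-2-pivaloyloxybenzyl)-1,3-dimethyl-4-(trifluoromethylsulfonyloxy)cyclohex-3-ene-1-carbaldehyde | CC1=C(OS(=O)(=O)C(F)(F)F)C[C@H](Br)[C@@](C)(C=O)[C@@H]1Cc1cc(Br)ccc1OC(=O)C(C)(C)C | intermediate
16 | (1R,2R,6S)-6-bromo-2-(5-bromo-2-pivaloyloxybenzyl)-1,3-dimethylcyclohex-3-ene-1-carbaldehyde | CC1=CC[C@H](Br)[C@@](C)(C=O)[C@@H]1Cc1cc(Br)ccc1OC(=O)C(C)(C)C | intermediate
17 | 4-bromo-2-{[(1R,5S,6S)-5-bromo-6-ethenyl-2,6-dimethylcyclohex-2-en-1-yl]methyl}phenyl pivalate | CC1=CC[C@H](Br)[C@@](C)(C=C)[C@@H]1Cc1cc(Br)ccc1OC(=O)C(C)(C)C | intermediate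
18 | pent-4-yn-1-ol | C#CCCCO | starting material
19 | (E)-alkenylalane from 18 (Me2Al on C9, O–AlMe2) | C[Al](C)/C=C(C)/CCCO[Al](C)C | intermediate
20 | (E)-5-iodo-4-methylpent-4-en-1-ol | OCCC/C(C)=C/I | intermediate
21 | (E)-5-iodo-4-methylpent-4-enoic acid | OC(=O)CC/C(C)=C/I | intermediate
22 | B-alkyl-9-BBN borane from 17 (boron on C8) | CC1=CC[C@H](Br)[C@@](C)(CCB2C3CCCC2CCC3)[C@@H]1Cc1cc(Br)ccc1OC(=O)C(C)(C)C | intermediate
23 | (4E)-7-[(1S,2R,6S)-6-bromo-2-(5-bromo-2-pivaloyloxybenzyl)-1,3-dimethylcyclohex-3-en-1-yl]-4-methylhept-4-enoic acid | CC1=CC[C@H](Br)[C@@](C)(CC/C=C(C)/CCC(=O)O)[C@@H]1Cc1cc(Br)ccc1OC(=O)C(C)(C)C | intermediate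
24 | (5S)-5-{(1R)-1-bromo-3-[(1S,2R,6S)-6-bromo-2-(5-bromo-2-pivaloyloxybenzyl)-1,3-dimethylcyclohex-3-en-1-yl]propyl}-5-methyloxolan-2-one | CC1=CC[C@H](Br)[C@@](C)(CC[C@@H](Br)[C@@]2(C)OC(=O)CC2)[C@@H]1Cc1cc(Br)ccc1OC(=O)C(C)(C)C | intermediate
25 | (4S,5R)-5-bromo-7-[(1S,2R,6S)-6-bromo-2-(5-bromo-2-hydroxybenzyl)-1,3-dimethylcyclohex-3-en-1-yl]-4-hydroxy-N-methoxy-N,4-dimethylheptanamide | CC1=CC[C@H](Br)[C@@](C)(CC[C@@H](Br)[C@@](C)(O)CCC(=O)N(C)OC)[C@@H]1Cc1cc(Br)ccc1O | intermediate
26 | aryl TBS ether of 25 (C10–OH free) | CC1=CC[C@H](Br)[C@@](C)(CC[C@@H](Br)[C@@](C)(O)CCC(=O)N(C)OC)[C@@H]1Cc1cc(Br)ccc1O[Si](C)(C)C(C)(C)C | intermediate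
27 | (4S,5R)-5-bromo-7-[(1S,2R,6S)-6-bromo-2-(5-bromo-2-(tert-butyldimethylsilyloxy)benzyl)-1,3-dimethylcyclohex-3-en-1-yl]-N-methoxy-N,4-dimethyl-4-(triethylsilyloxy)heptanamide | CC1=CC[C@H](Br)[C@@](C)(CC[C@@H](Br)[C@@](C)(O[Si](CC)(CC)CC)CCC(=O)N(C)OC)[C@@H]1Cc1cc(Br)ccc1O[Si](C)(C)C(C)(C)C | intermediate
28 | isopropenylmagnesium bromide | C=C(C)[Mg]Br | starting material
29 | (6S,7R)-7-bromo-9-[(1S,2R,6S)-6-bromo-2-(5-bromo-2-(tert-butyldimethylsilyloxy)benzyl)-1,3-dimethylcyclohex-3-en-1-yl]-2,6-dimethyl-6-(triethylsilyloxy)non-1-en-3-one | CC1=CC[C@H](Br)[C@@](C)(CC[C@@H](Br)[C@@](C)(O[Si](CC)(CC)CC)CCC(=O)C(C)=C)[C@@H]1Cc1cc(Br)ccc1O[Si](C)(C)C(C)(C)C | intermediate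
30 | (3S,6S,7R)-7-bromo-9-[(1S,2R,6S)-6-bromo-2-(5-bromo-2-(tert-butyldimethylsilyloxy)benzyl)-1,3-dimethylcyclohex-3-en-1-yl]-2,6-dimethyl-6-(triethylsilyloxy)non-1-en-3-ol | CC1=CC[C@H](Br)[C@@](C)(CC[C@@H](Br)[C@@](C)(O[Si](CC)(CC)CC)CC[C@@H](C(C)=C)O)[C@@H]1Cc1cc(Br)ccc1O[Si](C)(C)C(C)(C)C | intermediate
31 | 15-membered lactone (5S,6S,9R,10S,13S,14R) with isopropenyl on C13 and C10–OSiEt3 and Ar4–OSiMe2t-Bu | CC1=CC[C@H](Br)[C@@]2(C)CC[C@@H](Br)[C@@](C)(O[Si](CC)(CC)CC)CC[C@@H](C(C)=C)OC(=O)c3ccc(O[Si](C)(C)C(C)(C)C)c(c3)C[C@H]12 | intermediate
32 | bis-silyl ether of the target (C10–OSiEt3 and Ar4–OSiMe2t-Bu; CMe2Br on C13) | CC1=CC[C@H](Br)[C@@]2(C)CC[C@@H](Br)[C@@](C)(O[Si](CC)(CC)CC)CC[C@@H](C(C)(C)Br)OC(=O)c3ccc(O[Si](C)(C)C(C)(C)C)c(c3)C[C@H]12 | intermediate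
33 | CNP0215732.1 (5S,6S,9R,10S,13S,14R) | CC1=CC[C@H](Br)[C@@]2(C)CC[C@@H](Br)[C@@](C)(O)CC[C@@H](C(C)(C)Br)OC(=O)c3ccc(O)c(c3)C[C@H]12 | target

## Step count and least certain steps

Total: 22 steps. Longest linear sequence: 19 steps (steps 1–6, 8–11, 14–22).

**Step 15 (key step).** The likely failures are weak face discrimination, because a trialkyl alkene gives the catalyst less to recognise than the aryl-substituted alkenes of the established scope, and some bromonium formation at C2=C3. Fallback: setting out from 23, the bromolactonisation is run without a chiral catalyst (NBS, NaHCO3, MeCN, 0 °C), relying only on the substrate-independent anti, Markovnikov course. This should give 24 together with the (9S,10R)-bromo lactone F1. The two are diastereomers because ring A is already enantiopure, so they are parted by chromatography or crystallisation and the route is rejoined at 24. F1 can be sent back to 23 by zinc in acetic acid (reductive elimination). Stereocontrol by catalyst is replaced by separation and recycling.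

**Step 8.** The likely failures are erosion of the formyl-exo preference (giving the C14 epimer), insufficient face selectivity with this β-bromo enal, or stepwise addition at the bromine-bearing carbon followed by loss of bromide. Fallback: setting out from 10 and 13, the cycloaddition is promoted by a stoichiometric, bulky, achiral aluminium aryloxide, Al(OC6H3-2,6-Ph2)3, in toluene at −78 °C. Its pocket encloses the formyl group and enforces the exo mode. This gives the racemate, that is 14 with the mirror-image (1S,2S,6R) adduct F2, which is resolved by preparative chromatography on a chiral stationary phase. The route is rejoined at 14. Asymmetric catalysis is replaced by a racemic, exo-enforced cycloaddition and physical resolution.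

**Step 20.** The likely failures are slow capture of the aroylpalladium by the hindered C13 hydroxyl, leading to oligomers or loss of the aryl bromide by reduction, and attack of palladium on a secondary C–Br bond at 90 °C. Fallback: setting out from 30, carbon–carbon bond formation is separated from ring closure. Hydroxycarbonylation at ordinary concentration (Pd(OAc)2, Xantphos, CO, water, Et3N, dioxane, 80 °C) gives the seco acid F3. Shiina macrolactonisation (2-methyl-6-nitrobenzoic anhydride, DMAP, toluene, slow addition, rt) then closes the ring and the route is rejoined at 31.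

**Step 16.** The likely failures are displacement of the C9 bromide by the C10 alkoxide released on ring opening (epoxide formation) and incomplete aminolysis of the hindered aryl pivalate. Fallback: setting out from 24, a reductive route is used.
- i-Bu2AlH (CH2Cl2, −78 °C) reduces the lactone to the lactol and the pivalate to the phenol, giving the lactol phenol F4, in which O10 stays tied up in the ring.
- Excess 28 (THF, 0 °C) adds to the open aldehyde form to give the triol F5 as a C13 epimer mixture.
- MnO2 (CH2Cl2, rt) oxidises only the allylic alcohol to the hydroxy enone F6.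
- Silylation under the conditions of step 17 rejoins the route at 29, and C13 is then set by step 19 as before.

**Step 21.** The likely failures are competing hydrogen-atom transfer to C2=C3 and capture of hydrogen instead of bromine by the tertiary radical. Fallback: setting out from 31, an ionic two-stage Markovnikov sequence replaces the radical step. Oxymercuration (Hg(OAc)2, THF/H2O, 0 °C) should be far faster at the unhindered 1,1-disubstituted alkene than at the ring alkene, and gives the organomercurial F7. This is reduced in the same flask with NaBH4 to the tertiary alcohol F8. Me3SiBr (CH2Cl2, −40 °C) then exchanges the tertiary hydroxyl for bromide with the help of the neighbouring ester, rejoining the route at 32.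

## Further compounds

F1 | step 15 | (9S,10R)-bromo lactone, C9/C10 diastereomer of 24 | CC1=CC[C@H](Br)[C@@](C)(CC[C@H](Br)[C@]2(C)OC(=O)CC2)[C@@H]1Cc1cc(Br)ccc1OC(=O)C(C)(C)C
F2 | step 8 | (1S,2S,6R) adduct, enantiomer of 14 | CC1=C(O[Si](C(C)C)(C(C)C)C(C)C)C[C@@H](Br)[C@](C)(C=O)[C@H]1Cc1cc(Br)ccc1OC(=O)C(C)(C)C
F3 | step 20 | seco acid (Ar1–CO2H, C13–OH, C10–OSiEt3, Ar4–OSiMe2t-Bu) | CC1=CC[C@H](Br)[C@@](C)(CC[C@@H](Br)[C@@](C)(O[Si](CC)(CC)CC)CC[C@@H](C(C)=C)O)[C@@H]1Cc1cc(C(=O)O)ccc1O[Si](C)(C)C(C)(C)C
F4 | step 16 | lactol phenol (anomer mixture) | CC1=CC[C@H](Br)[C@@](C)(CC[C@@H](Br)[C@@]2(C)OC(O)CC2)[C@@H]1Cc1cc(Br)ccc1O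
F5 | step 16 | triol (C13 epimer mixture) | CC1=CC[C@H](Br)[C@@](C)(CC[C@@H](Br)[C@@](C)(O)CCC(O)C(C)=C)[C@@H]1Cc1cc(Br)ccc1O
F6 | step 16 | hydroxy enone with free phenol | CC1=CC[C@H](Br)[C@@](C)(CC[C@@H](Br)[C@@](C)(O)CCC(=O)C(C)=C)[C@@H]1Cc1cc(Br)ccc1O
F7 | step 21 | organomercurial (acetoxymercurio-methyl carbinol on C13) | CC1=CC[C@H](Br)[C@@]2(C)CC[C@@H](Br)[C@@](C)(O[Si](CC)(CC)CC)CC[C@@H](C(C)(O)C[Hg]OC(C)=O)OC(=O)c3ccc(O[Si](C)(C)C(C)(C)C)c(c3)C[C@H]12
F8 | step 21 | tertiary alcohol (CMe2OH on C13) | CC1=CC[C@H](Br)[C@@]2(C)CC[C@@H](Br)[C@@](C)(O[Si](CC)(CC)CC)CC[C@@H](C(C)(C)O)OC(=O)c3ccc(O[Si](C)(C)C(C)(C)C)c(c3)C[C@H]12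
A1 | alternative 1 | 19-membered (E,E)-dienyl lactone | C/C1=C\Cc2cc(ccc2OC(C)=O)C(=O)O[C@H](C(C)(C)Br)CC[C@](C)(O[Si](CC)(CC)CC)[C@H](Br)CC/C(C)=C/CC1
A2 | alternative 1 | target as phenol acetate and C10 triethylsilyl ether | CC1=CC[C@H](Br)[C@@]2(C)CC[C@@H](Br)[C@@](C)(O[Si](CC)(CC)CC)CC[C@@H](C(C)(C)Br)OC(=O)c3ccc(OC(C)=O)c(c3)C[C@H]12
A3 | alternative 2 | aryl bromide alcohol with 9,10-epoxide | CC1=CC[C@H](Br)[C@@](C)(CC[C@@H]2O[C@@]2(C)CC[C@@H](C(C)=C)O)[C@@H]1Cc1cc(Br)ccc1O[Si](C)(C)C(C)(C)C
A4 | alternative 2 | 15-membered lactone with 9,10-epoxide, isopropenyl group and phenol silyl ether | CC1=CC[C@H](Br)[C@@]2(C)CC[C@@H]3O[C@@]3(C)CC[C@@H](C(C)=C)OC(=O)c3ccc(O[Si](C)(C)C(C)(C)C)c(c3)C[C@H]12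
A5 | alternative 3 | bis-silyl diene | C=C(O[Si](C)(C)C(C)(C)C)/C(C)=C/Cc1cc(Br)ccc1O[Si](C)(C)C(C)(C)C
A6 | alternative 3 | ring A aldehyde with C3 silyl enol ether and phenol silyl ether | CC1=C(O[Si](C)(C)C(C)(C)C)C[C@H](Br)[C@@](C)(C=O)[C@@H]1Cc1cc(Br)ccc1O[Si](C)(C)C(C)(C)C
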